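**Retrosynthetic overview**
- Target 10 comes from 4-ethoxy-2H-chromene 9 by hydrolysis of the C4 enol ether; C4 of the ketone is the oxygen-bearing carbon of an ynol ether.
- 9 comes from an aryloxy oxocarbenium ion and ethoxyacetylene 6 by a cationic formal (4+2) annulation that forms C2–C3 and C4–C4a. Ring C is the only ring made, and it is made last; rings A and B arrive intact.
- The oxocarbenium precursor 5 is the O-aryl O-pivaloyl acetal of aldehyde 1, assembled from 1, pivaloyl chloride and phenol 3 (C2–O1 bond by phenoxide alkylation).
- Feature: C2 carries O1 and the electron-rich ring B, so it can be a stabilized aldehyde-level cation. C4a is one of the two symmetry-equivalent carbons of the 3,5-dimethoxyphenoxy ring A ortho to O1, each ortho to one methoxy group (C5) and para to the other (C7).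

Key step: step 3

Remark on the chemistry: the leaving group on C2 is pivalate, not an alkoxy group. An alkyl aryl acetal is expected to ionize mainly by loss of the phenol (the better leaving group, with the alkoxy group as the better donor), which would give the wrong oxocarbenium ion and free a C-nucleophilic phenol. The catalyst is a confined imidodiphosphorimidate (IDPi) Brønsted acid built from two 3,3'-diaryl-1,1'-bi-2-naphthol units with N-trifluoromethylsulfonyl groups; the 3,3'-aryl group is to be screened. In step 3 the acid is used as whichever enantiomer delivers the (S) product.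

Step 1
Reactants: 1 2,3,4-trimethoxybenzaldehyde
Product: 2 chloro(2,3,4-trimethoxyphenyl)methyl pivalate (racemic)
Conditions: PivCl (1.1 equiv), ZnCl2 (3 mol%), CH2Cl2, 0 °C to rt; solution used at once
Reagents that add atoms: pivaloyl chloride, CC(C)(C)C(=O)Cl
Why: ZnCl2-catalysed addition of an acyl chloride across the aldehyde C=O (1-chloroalkyl ester formation) should give the α-chloro ester, whose new stereocenter is racemic and is erased in step 3.

Step 2
Reactants: 2 chloro(2,3,4-trimethoxyphenyl)methyl pivalate, 3 3,5-dimethoxyphenol
Product: 5 (3,5-dimethoxyphenoxy)(2,3,4-trimethoxyphenyl)methyl pivalate (racemic), via sodium 3,5-dimethoxyphenoxide 4 (not isolated)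
Conditions: 3, NaH, THF, 0 °C; then 2, −40 to 0 °C; cold NaHCO3 work-up, Et3N-deactivated silica
Reagents that add atoms: none
Why: Williamson-type O-alkylation of the phenoxide by the readily ionizing α-chloro ester (the reaction that makes acyloxyalkyl aryl ethers) should join ring A to C2 through O1 at low temperature, the bulky pivalate resisting acyl transfer to phenoxide; the acetal stereocenter is racemic and of no consequence.

Step 3
Reactants: 5 (3,5-dimethoxyphenoxy)(2,3,4-trimethoxyphenyl)methyl pivalate, 6 ethoxyacetylene
Product: 9 (S)-4-ethoxy-5,7-dimethoxy-2-(2,3,4-trimethoxyphenyl)-2H-chromene, via aryloxy oxocarbenium ion 7 (not isolated), via ethoxyvinyl cation 8 (not isolated)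
Conditions: IDPi acid (5 mol%, the enantiomer that gives (S)-9, added last), 6 (3 equiv), toluene, −78 °C; Et3N quench
Reagents that add atoms: none
Why: Proposed new method: the imidodiphosphorimidate acid protonates the pivalate carbonyl of 5, pivalic acid leaves and the planar (E)-aryloxy oxocarbenium ion 7 forms as a contact ion pair with the confined chiral anion; the nucleophilic terminal carbon of 6 adds to C2 (C2–C3 bond) to give the ethoxy-stabilized vinyl cation 8, the ring A carbon ortho to O1 attacks its cationic carbon (C4–C4a bond), and loss of the arenium proton returns the acid. The closest known reaction types are the Lewis acid-mediated oxa-Povarov annulation of aryloxy oxocarbenium ions with alkenes to chromans and the counteranion-controlled addition of silyl nucleophiles to oxocarbenium ions released from acyloxy acetals; an ynol ether partner and an enantioselective annulation are not precedented. Ring C closes by a six-membered intramolecular Friedel–Crafts alkenylation, 6-endo with respect to the C3=C4 unit of the linear vinyl cation, which completes a stepwise formal (4+2) annulation. The C2 stereocenter is set in the C2–C3 bond formation, where the anion pocket shields one face of 7, and it is not touched in the ring closure; the antipode of the acid that gives (S) is chosen by experiment. The step needs the right sense of ionization, which the pivalate secures because it is a better leaving group and a poorer donor than the aryloxy group, the right regiochemistry of alkyne attack, which the polarization of the ynol ether secures, and fast ring closure, which the two symmetry-equivalent ortho carbons of ring A secure, each being ortho to one methoxy group and para to the other. The alkyne is used in excess because the pivalic acid set free adds to it under acid catalysis.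

Step 4
Reactants: 9 (S)-4-ethoxy-5,7-dimethoxy-2-(2,3,4-trimethoxyphenyl)-2H-chromene
Product: 10 (S)-5,7-dimethoxy-2-(2,3,4-trimethoxyphenyl)chroman-4-one
Conditions: 0.1 M aq. HCl, THF, 0 °C
Reagents that add atoms: water, O
Why: Acid-catalysed enol ether hydrolysis (C3 protonation, addition of water at the C4 oxocarbenium carbon, loss of ethanol) should give the C4 ketone without involving C2, and the cold, dilute acid is chosen to avoid retro-oxa-Michael opening of ring C, which would erode the C2 configuration.

**Compound list**
1 | 2,3,4-trimethoxybenzaldehyde | COc1ccc(C=O)c(OC)c1OC | starting material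
2 | chloro(2,3,4-trimethoxyphenyl)methyl pivalate (racemic) | CC(C)(C)C(=O)OC(Cl)c1ccc(OC)c(OC)c1OC | intermediate
3 | 3,5-dimethoxyphenol | COc1cc(O)cc(OC)c1 | starting material
4 | sodium 3,5-dimethoxyphenoxide | [Na+].[O-]c1cc(OC)cc(OC)c1 | intermediate
5 | (3,5-dimethoxyphenoxy)(2,3,4-trimethoxyphenyl)methyl pivalate (racemic) | CC(C)(C)C(=O)OC(Oc1cc(OC)cc(OC)c1)c1ccc(OC)c(OC)c1OC | intermediate
6 | ethoxyacetylene | CCOC#C | starting material
7 | (3,5-dimethoxyphenyl)[(2,3,4-trimethoxyphenyl)methylidene]oxonium (cation of the ion pair with the IDPi anion) | COc1cc(OC)cc([O+]=Cc2ccc(OC)c(OC)c2OC)c1 | intermediate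
8 | (S)-3-(3,5-dimethoxyphenoxy)-1-ethoxy-3-(2,3,4-trimethoxyphenyl)prop-1-en-1-ylium (cation of the ion pair with the IDPi anion) | CCO[C+]=C[C@H](Oc1cc(OC)cc(OC)c1)c1ccc(OC)c(OC)c1OC | intermediate
9 | (S)-4-ethoxy-5,7-dimethoxy-2-(2,3,4-trimethoxyphenyl)-2H-chromene | COc1cc(OC)c2c(c1)O[C@H](c1ccc(OC)c(OC)c1OC)C=C2OCC | intermediate
10 | (S)-5,7-dimethoxy-2-(2,3,4-trimethoxyphenyl)chroman-4-one | COc1cc(OC)c2c(c1)O[C@H](c1ccc(OC)c(OC)c1OC)CC2=O | target

Total step count: 4. Longest linear sequence: 4 steps (1 → 2 → 5 → 9 → 10); phenol 3 and alkyne 6 enter convergently.

**Steps most likely to fail**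

Step 3. What may go wrong:
- the acid may consume the ynol ether (protonation, addition of pivalic acid) faster than the ynol ether adds to 7;
- cation 8 may be captured by pivalate or by the ether oxygen (ending in an acyclic cinnamate-type ester) before ring closure;
- ring A of a second molecule may attack 7 intermolecularly;
- the counteranion may give weak facial control.

The fallback uses known chemistry, sets out from 5 and comes back at 10. Compound 5 is treated with 1,1-bis(trimethylsilyloxy)ethene and the (S,S)-imidodiphosphorimidate acid (written as a placeholder; if it gives the (R) product, the (R,R) acid is used) in toluene at −78 °C. The acid is silylated under these conditions and acts as a silylium Lewis acid with the chiral anion as counterion. This Mukaiyama-type addition of a silyl ketene acetal to oxocarbenium ion 7 is a known class of counteranion-controlled reaction. It should give trimethylsilyl (S)-3-(3,5-dimethoxyphenoxy)-3-(2,3,4-trimethoxyphenyl)propanoate F1, which is hydrolysed on aqueous work-up to (S)-3-(3,5-dimethoxyphenoxy)-3-(2,3,4-trimethoxyphenyl)propanoic acid F2. Trifluoroacetic anhydride in CH2Cl2 at 0 °C should then close ring C by intramolecular Friedel–Crafts acylation at the ring A carbon ortho to O1 and give 10 directly.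

Step 2. What may go wrong:
- C-alkylation of the ambident, highly activated phenoxide;
- acyl transfer from the ester to phenoxide;
- a second substitution to the diaryl acetal;
- decomposition of the acid-labile acetal ester during purification.

The fallback avoids the phenoxide alkylation of a halo ester altogether; it sets out from 1 and 3 and comes back at 9. Aldehyde 1 with CHCl3 and DBU should give 2,2,2-trichloro-1-(2,3,4-trimethoxyphenyl)ethanol F3. A Jocic reaction of this carbinol with phenol 3 and NaOH in aqueous dimethoxyethane should give 2-(3,5-dimethoxyphenoxy)-2-(2,3,4-trimethoxyphenyl)acetic acid F4. Oxidative decarboxylation with Pb(OAc)4 and pyridine in THF should give (3,5-dimethoxyphenoxy)(2,3,4-trimethoxyphenyl)methyl acetate F5. This acetate takes the place of 5 in step 3, with acetic acid as the leaving group, and gives 9.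

Step 1. What may go wrong: the addition equilibrium may lie on the side of the strongly donor-stabilized aldehyde, and the adduct may revert during handling.

The fallback makes the halo ester by cleavage of an acylal; it sets out from 1 and comes back at 5. Aldehyde 1 with pivalic anhydride and FeCl3 (catalytic) should give the isolable (2,3,4-trimethoxyphenyl)methylene bis(2,2-dimethylpropanoate) F6. Bromotrimethylsilane with ZnBr2 (catalytic) in CH2Cl2 should convert it into bromo(2,3,4-trimethoxyphenyl)methyl pivalate F7. This bromide is used in place of 2 under the conditions of step 2 to give 5.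

**Further compounds**
F1 | step 3 | trimethylsilyl (S)-3-(3,5-dimethoxyphenoxy)-3-(2,3,4-trimethoxyphenyl)propanoate | C[Si](C)(C)OC(=O)C[C@H](Oc1cc(OC)cc(OC)c1)c1ccc(OC)c(OC)c1OC
F2 | step 3 | (S)-3-(3,5-dimethoxyphenoxy)-3-(2,3,4-trimethoxyphenyl)propanoic acid | OC(=O)C[C@H](Oc1cc(OC)cc(OC)c1)c1ccc(OC)c(OC)c1OC
F3 | step 2 | 2,2,2-trichloro-1-(2,3,4-trimethoxyphenyl)ethanol (racemic) | OC(c1ccc(OC)c(OC)c1OC)C(Cl)(Cl)Cl
F4 | step 2 | 2-(3,5-dimethoxyphenoxy)-2-(2,3,4-trimethoxyphenyl)acetic acid (racemic) | OC(=O)C(Oc1cc(OC)cc(OC)c1)c1ccc(OC)c(OC)c1OC
F5 | step 2 | (3,5-dimethoxyphenoxy)(2,3,4-trimethoxyphenyl)methyl acetate (racemic) | CC(=O)OC(Oc1cc(OC)cc(OC)c1)c1ccc(OC)c(OC)c1OC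
F6 | step 1 | (2,3,4-trimethoxyphenyl)methylene bis(2,2-dimethylpropanoate) | CC(C)(C)C(=O)OC(OC(=O)C(C)(C)C)c1ccc(OC)c(OC)c1OC
F7 | step 1 | bromo(2,3,4-trimethoxyphenyl)methyl pivalate (racemic) | CC(C)(C)C(=O)OC(Br)c1ccc(OC)c(OC)c1OC
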